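**Assumption:** I take the SMILES stereochemistry as drawn (trans-fused hydroazulene, angular Me and D–H anti). The phenol is carried as its TBS ether until the last step.

**Atom labels used in the steps.**
- E = quaternary C–Me.
- D = ring-fusion CH.
- K = C(OH)(iPr).
- C = CH–O-aroyl.
- A = C(=CH2).
- J = CH–OH.
- In azulene numbering: K = C1, E = C3a, J = C5, A = C6, C = C8, D = C8a.

**Retrosynthesis**
1. Ferugin comes from a trisubstituted 5,6-epoxide by Ti(III)-mediated isomerisation, which gives the exocyclic methylene and the J–OH together. That epoxide comes from the Δ5,6-cycloheptene ester.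
2. The tertiary carbinol K comes from iPr–La addition to the C1 ketone. The C8-aroyl ester comes from the C8 alcohol of a β-hydroxy ketone.
3. The C8-OH and 8a-H pair (trans-fused) comes from α,β-epoxy-ketone reduction with SmI2, made by Weitz–Scheffer epoxidation of the enone. The enone comes from dehydration of an aldol adduct.
4. The seven-membered ring is closed last, by RCM of an allyl/methallyl-carbinol diene. The diene comes from a Mukaiyama aldol of the regiodefined enol ether made by Cu-catalysed asymmetric conjugate addition of Me to 3-allylcyclopentenone.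
5. Ring order: cyclopentane first (this sets the quaternary centre), then the cycloheptene by RCM.

## Route

**Step 1**
Reactants: 1, 3-ethoxycyclopent-2-en-1-one
Product: 2, 3-allylcyclopent-2-en-1-one
Conditions: allylMgBr, THF, 0 °C; then 2 M HCl, rt
Reagents that add atoms: allylmagnesium bromide, C=CC[Mg]Br; water (hydrolysis of the enol ether gives the ketone O), O
Why: Stork–Danheiser 1,2-addition then acid transposition of the vinylogous ester gives the β-allyl enone; no stereocentre is formed.

**Step 2**
Reactants: 2
Product: 3, (R)-trimethyl{[3-methyl-3-(prop-2-en-1-yl)cyclopent-1-en-1-yl]oxy}silane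
Conditions: MeMgBr, CuBr·SMe2 (5 mol %), Josiphos-type ligand (6 mol %), t-BuOMe, –78 °C; then TMSCl, –78 → 0 °C
Reagents that add atoms: methylmagnesium bromide, C[Mg]Br; chlorotrimethylsilane, C[Si](C)(C)Cl
Why: Cu-catalysed asymmetric conjugate addition of Me to the β,β-disubstituted enone sets quaternary carbon E (ligand enantiomer chosen for R), and the Mg enolate is trapped as the C2 (D-side) TMS enol ether, which fixes the regiochemistry of the later aldol.

**Step 3**
Reactants: 4, 3-methylbut-3-en-1-ol
Product: 5, 3-methylbut-3-enal
Conditions: Dess–Martin periodinane, NaHCO3, CH2Cl2, 0 °C; crude aldehyde used immediately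
Reagents that add atoms: none
Why: mild oxidation of the primary alcohol to the aldehyde without isomerising the β,γ-alkene.

**Step 4**
Reactants: 3 and 5
Product: 6, (3R)-2-(1-hydroxy-3-methylbut-3-en-1-yl)-3-methyl-3-allylcyclopentan-1-one (mixture at C–OH and D)
Conditions: BF3·OEt2, CH2Cl2, –78 °C; then aq. NaHCO3
Reagents that add atoms: none
Why: Mukaiyama aldol forms the D–C bond; the two new stereocentres are temporary (both are destroyed in Step 6), so diastereoselectivity does not matter, and E is untouched.

**Step 5**
Reactants: 6
Product: 7, (3aR)-8-hydroxy-3a,6-dimethyl-hexahydroazulen-1-one with a C5=C6 alkene (C8/C8a mixture)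
Conditions: Hoveyda–Grubbs II (5 mol %), toluene (5 mM), 80 °C
Reagents that add atoms: none
Why: ring-closing metathesis of the monosubstituted allyl and the 1,1-disubstituted methallyl alkene closes the seven-membered ring and forms the trisubstituted Z-cycloheptene that later becomes the exocyclic alkene.

**Step 6**
Reactants: 7
Product: 8, (3aR)-3a,6-dimethyl-3,3a,4,7-tetrahydro-2H-azulen-1-one (C8=C8a enone plus C5=C6 alkene)
Conditions: MsCl, Et3N, CH2Cl2, 0 °C; then DBU, rt
Reagents that add atoms: none
Why: mesylation then E1cB elimination of the β-mesyloxy ketone gives the ring-constrained cis enone and erases the temporary C8/C8a stereocentres.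

**Step 7**
Reactants: 8
Product: 9, 8,8a-epoxy ketone, O on the face anti to the 3a-methyl
Conditions: 30 % H2O2, 2 M NaOH (cat.), MeOH/THF, 0 °C
Reagents that add atoms: hydrogen peroxide, OO
Why: Weitz–Scheffer nucleophilic epoxidation is chemoselective for the enone over the isolated alkene, and attack anti to the axial angular methyl sets the C8–O configuration.

**Step 8**
Reactants: 9
Product: 10, (3aR)-8-hydroxy-3a,6-dimethyl-hexahydroazulen-1-one, with 8-OH and 8a-H cis to each other and both anti to 3a-Me
Conditions: SmI2 (2.5 equiv), THF/MeOH, –78 °C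
Reagents that add atoms: none (MeOH supplies only H)
Why: SmI2 cleaves the α C–O bond of the α,β-epoxy ketone (Molander reduction), so the C8–O keeps its configuration, and the Sm enolate is protonated anti to the angular methyl, giving the trans ring fusion.

**Step 9**
Reactants: 11, 4-hydroxybenzoic acid
Product: 12, 4-(tert-butyldimethylsilyloxy)benzoic acid
Conditions: TBSCl (2.2 equiv), imidazole, DMF, rt; then K2CO3, MeOH/H2O
Reagents that add atoms: TBSCl, CC(C)(C)[Si](C)(C)Cl
Why: double silylation followed by mild base selectively cleaves the silyl ester and leaves the aryl TBS ether.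

**Step 10**
Reactants: 10 and 12
Product: 13, the 8-O-[4-(TBSO)benzoate] of 10
Conditions: 12, 2,4,6-Cl3C6H2COCl, Et3N, THF, rt; then 10, DMAP (3 equiv), toluene, 60 °C
Reagents that add atoms: none
Why: Yamaguchi esterification by acyl transfer leaves the C8 stereocentre untouched.

**Step 11**
Reactants: 13
Product: 14, the 1-hydroxy-1-isopropyl compound (K–OH up, iPr anti to the C8 substituent)
Conditions: iPrMgCl·LaCl3·2LiCl (3 equiv), THF, –78 → –40 °C
Reagents that add atoms: isopropylmagnesium chloride, CC(C)[Mg]Cl
Why: the organolanthanum adds to the ketone in preference to the aryl ester, and it attacks the face anti to the adjacent C8 substituent and the angular Me (1,2-addition to a 2-substituted cyclopentanone), which sets K.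

**Step 12**
Reactants: 14
Product: 15, the 5,6-epoxide, O anti to 3a-Me
Conditions: mCPBA, NaHCO3, CH2Cl2, 0 °C
Reagents that add atoms: mCPBA, OOC(=O)c1cccc(Cl)c1
Why: Prilezhaev epoxidation of the only alkene occurs from the face anti to the angular methyl, and this face fixes the configuration of J.

**Step 13**
Reactants: 15
Product: 16, ferugin
Conditions: Cp2TiCl2 (20 mol %), Zn, 2,4,6-collidine, TMSCl, THF, rt; then TBAF, AcOH, THF, 0 °C
Reagents that add atoms: none (TMS and TBS groups are removed again)
Why: Ti(III) epoxide opening (Nugent–RajanBabu/Oltra type) homolyses the tertiary C6–O bond, and β-H loss from the methyl gives the exocyclic methylene while the J–O bond, and hence J–OH, is retained; TBAF then removes the silyl groups.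

## Compound list
1 | 3-ethoxycyclopent-2-en-1-one | CCOC1=CC(=O)CC1 | starting material
2 | 3-allylcyclopent-2-en-1-one | C=CCC1=CC(=O)CC1 | intermediate
3 | (R)-TMS enol ether of 3-allyl-3-methylcyclopentanone | C=CC[C@@]1(C)CCC(O[Si](C)(C)C)=C1 | intermediate
4 | 3-methylbut-3-en-1-ol | CC(=C)CCO | starting material
5 | 3-methylbut-3-enal | CC(=C)CC=O | intermediate
6 | aldol adduct (C–OH/D epimer mixture, 3R) | C=CC[C@@]1(C)CCC(=O)C1C(O)CC(C)=C | intermediate
7 | 8-hydroxy-3a,6-dimethyl-hydroazulen-1-one, 5,6-ene (3aR, C8/C8a mixture) | O=C1CC[C@]2(C)CC=C(C)CC(O)C12 | intermediate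
8 | 3a,6-dimethyl-3,3a,4,7-tetrahydro-2H-azulen-1-one (8,8a-ene) | O=C1CC[C@]2(C)CC=C(C)CC=C12 | intermediate
9 | 8,8a-epoxy ketone | O=C1CC[C@]2(C)CC=C(C)C[C@@H]3O[C@]123 | intermediate
10 | β-hydroxy ketone (8-OH and 8a-H cis, trans-fused) | O=C1CC[C@]2(C)CC=C(C)C[C@H](O)[C@@H]12 | intermediate
11 | 4-hydroxybenzoic acid | O=C(O)c1ccc(O)cc1 | starting material
12 | 4-(TBSO)benzoic acid | O=C(O)c1ccc(O[Si](C)(C)C(C)(C)C)cc1 | intermediate
13 | 4-(TBSO)benzoate of 10 | O=C1CC[C@]2(C)CC=C(C)C[C@H](OC(=O)c3ccc(O[Si](C)(C)C(C)(C)C)cc3)[C@@H]12 | intermediate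
14 | 1-hydroxy-1-isopropyl ester, 5,6-ene | CC=1C[C@H](OC(=O)c2ccc(O[Si](C)(C)C(C)(C)C)cc2)[C@@H]2[C@](C)(CC[C@@]2(O)C(C)C)CC=1 | intermediate
15 | 5,6-epoxide of 14 | C[C@@]12C[C@H](OC(=O)c3ccc(O[Si](C)(C)C(C)(C)C)cc3)[C@@H]3[C@](C)(CC[C@@]3(O)C(C)C)C[C@@H]1O2 | intermediate
16 | ferugin | C=C1C[C@H](OC(=O)c2ccc(O)cc2)[C@@H]2[C@](C)(CC[C@@]2(O)C(C)C)C[C@@H]1O | target

**Total steps: 13. Longest linear sequence: 11** (1 → 2 → 3 → 6 → 7 → 8 → 9 → 10 → 13 → 14 → 15 → 16).

**Three steps most likely to fail**
1. **Step 2 (enantioselective conjugate addition to a cyclopentenone).** The ee for β,β-disubstituted cyclopentenones is often only moderate.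
   - Fallback: add Me2CuLi to 2 to make racemic 3, carry it through to the stable bicyclic ketone 7, and resolve by preparative chiral HPLC.
2. **Step 8 (D–H configuration).** Kinetic protonation of the Sm enolate might give the cis-fused isomer.
   - Fallback: add iPrCeCl2 to enone 8 (1,2-addition) to give the allylic tertiary alcohol, then hydroborate and oxidise the C8=C8a alkene. Syn addition anti to the angular Me gives the same 8-OH/8a-H relationship.
3. **Step 12 (epoxidation face).** The C8 ester and the angular Me flank the two faces of the C5=C6 alkene, so the selectivity is uncertain.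
   - Fallback: run the epoxidation and Ti(III) isomerisation on the free C8-alcohol with VO(acac)2/t-BuOOH, directed syn to C8–OH, and esterify last through a J-O-silyl intermediate.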